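**Retrosynthetic overview**
1. Target 13 ⇐ racemic isoflavanone 12 by transfer hydrogenation with dynamic kinetic resolution, which sets C3 and C4 (cis) in the last step.
2. 12 ⇐ tricyclic boronate 11 by removal of boron and benzylic oxidation.
3. 11 ⇐ aldehyde 10 by the key step: a boron-templated intramolecular ortho-hydroxyalkylation that closes pyran ring C (C4–C4a bond) and a 1,3,2-dioxaborinine across O4/O5 in one operation.
4. 10 ⇐ alkene 8 (hydroboration–oxidation, then oxidation) ⇐ Suzuki union of ring B bromide 3 and ring A vinyl bromide 6.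
5. Ring order: rings A and B are bought as arenes; ring C and the temporary boron ring form together in step 5; the boron ring is opened in step 6.

Assumption: the SMILES is read as the (3R,4R)-3,4-cis isoflavan-4-ol (aryl and 4-OH on the same face).

**Route**

Step 1
Reactants: 1 4-bromo-3-methoxyphenol; 2 1-bromo-3-methylbut-2-ene (prenyl bromide)
Product: 3 4-bromo-5-methoxy-2-(3-methylbut-2-en-1-yl)phenol
Conditions: NaH (1.05 equiv), PhMe, 0 °C; then 2, rt, 16 h
Reagents that add atoms: none
Why: Ortho-C-prenylation of a sodium phenoxide held as a tight ion pair in a non-polar solvent (ambident phenoxide C-alkylation), which takes place at the ortho carbon not flanked by the methoxy group.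

Step 2
Reactants: 4 5-methoxybenzene-1,3-diol; 5 2,3-dibromoprop-1-ene
Product: 6 3-[(2-bromoprop-2-en-1-yl)oxy]-5-methoxyphenol
Conditions: K2CO3, acetone, 50 °C (4 in threefold excess, recovered)
Reagents that add atoms: none
Why: Williamson ether synthesis at the allylic bromide (the vinylic bromide is inert to SN2), the excess of the symmetrical diol ensuring mono-etherification.

Step 3
Reactants: 3 4-bromo-5-methoxy-2-(3-methylbut-2-en-1-yl)phenol; 6 3-[(2-bromoprop-2-en-1-yl)oxy]-5-methoxyphenol
Product: 8 3-({2-[4-hydroxy-2-methoxy-5-(3-methylbut-2-en-1-yl)phenyl]prop-2-en-1-yl}oxy)-5-methoxyphenol, via aryl pinacol boronate 7 (not isolated)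
Conditions: B2pin2, PdCl2(dppf) (3 mol%), KOAc, 1,4-dioxane, 90 °C; then 6, aq K3PO4, 80 °C
Reagents that add atoms: bis(pinacolato)diboron, CC1(C)OB(OC1(C)C)B1OC(C)(C)C(C)(C)O1 (supplies the boryl group of 7, which leaves again when 8 forms)
Why: Miyaura borylation of the aryl bromide followed in the same flask by Suzuki–Miyaura coupling with the vinylic bromide, both of which tolerate free phenols.

Step 4
Reactants: 8 3-({2-[4-hydroxy-2-methoxy-5-(3-methylbut-2-en-1-yl)phenyl]prop-2-en-1-yl}oxy)-5-methoxyphenol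
Product: 9 rac-3-({3-hydroxy-2-[4-hydroxy-2-methoxy-5-(3-methylbut-2-en-1-yl)phenyl]propyl}oxy)-5-methoxyphenol
Conditions: 9-BBN (3.5 equiv), THF, 0 °C → rt; then NaOH, H2O2, 0 °C
Reagents that add atoms: hydrogen peroxide, OO
Why: Anti-Markovnikov hydroboration–oxidation in which 9-BBN adds to the 1,1-disubstituted alkene far faster than to the trisubstituted prenyl alkene, the new centre (later C3) being formed as a racemate because it is reset in step 7.

Step 5
Reactants: 9 rac-3-({3-hydroxy-2-[4-hydroxy-2-methoxy-5-(3-methylbut-2-en-1-yl)phenyl]propyl}oxy)-5-methoxyphenol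
Product: 11 rac-3,4-trans-3-[4-hydroxy-2-methoxy-5-(3-methylbut-2-en-1-yl)phenyl]-7-methoxychroman-4,5-diol 4,5-O-phenylboronate, via aldehyde 10 (not isolated)
Conditions: Dess–Martin periodinane, CH2Cl2, 0 °C; then PhB(OH)2 (1.2 equiv), EtCO2H (cat.), PhMe, 4 Å MS, 60 °C
Reagents that add atoms: phenylboronic acid, OB(O)c1ccccc1
Why: Proposed new method: Dess–Martin oxidation gives the β-aryloxy aldehyde 10, whose free ring A phenol condenses with PhB(OH)2 to an aryloxyboronic hemiester that binds the tethered aldehyde and delivers it through a six-membered chair-like transition state to the only ortho carbon the tether can reach (the one between the two oxygens), so that pyran ring C and the 1,3,2-dioxaborinine ring close in one operation with the 5-OH/7-OMe pattern fixed and the labile benzylic oxygen capped, the 3-aryl group expected equatorial (3,4-trans, racemic, of no consequence since both centres are reset), the closest known reaction type being the phenylboronic acid-templated ortho-hydroxyalkylation of phenols with aldehydes (Nagata reaction) that gives 2-phenyl-4H-1,3,2-benzodioxaborins, here run intramolecularly.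

Step 6
Reactants: 11 rac-3,4-trans-3-[4-hydroxy-2-methoxy-5-(3-methylbut-2-en-1-yl)phenyl]-7-methoxychroman-4,5-diol 4,5-O-phenylboronate
Product: 12 rac-5-hydroxy-3-[4-hydroxy-2-methoxy-5-(3-methylbut-2-en-1-yl)phenyl]-7-methoxychroman-4-one
Conditions: activated MnO2 (excess), CH2Cl2–MeOH 10:1 (wet), rt
Reagents that add atoms: none
Why: Solvolysis opens the boronate and MnO2 oxidises the liberated salicyl-type benzylic alcohol to the hydrogen-bonded aryl ketone (benzylic alcohol oxidation), which erases C4 and makes C3 epimerisable for the next step.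

Step 7
Reactants: 12 rac-5-hydroxy-3-[4-hydroxy-2-methoxy-5-(3-methylbut-2-en-1-yl)phenyl]-7-methoxychroman-4-one
Product: 13 (3R,4R)-3-[4-hydroxy-2-methoxy-5-(3-methylbut-2-en-1-yl)phenyl]-7-methoxy-3,4-dihydro-2H-chromene-4,5-diol
Conditions: RuCl[(R,R)-TsDPEN](p-cymene) (3 mol%), HCO2H/Et3N (1:1.3), EtOAc, 40 °C
Reagents that add atoms: none
Why: Noyori–Ikariya asymmetric transfer hydrogenation with dynamic kinetic resolution, in which Et3N racemises C3 through the enol while the (R,R)-catalyst reduces the (3R)-ketone faster and delivers hydride to C4 on the face opposite the 3-aryl group (aryl ketone to (R)-carbinol, as for chroman-4-one), giving the cis-(3R,4R) alcohol under non-acidic conditions.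

**Compound list**
1 | 4-bromo-3-methoxyphenol | COc1cc(O)ccc1Br | starting material
2 | 1-bromo-3-methylbut-2-ene | CC(C)=CCBr | starting material
3 | 4-bromo-5-methoxy-2-(3-methylbut-2-en-1-yl)phenol | COc1cc(O)c(CC=C(C)C)cc1Br | intermediate
4 | 5-methoxybenzene-1,3-diol | COc1cc(O)cc(O)c1 | starting material
5 | 2,3-dibromoprop-1-ene | C=C(Br)CBr | starting material
6 | 3-[(2-bromoprop-2-en-1-yl)oxy]-5-methoxyphenol | COc1cc(O)cc(OCC(Br)=C)c1 | intermediate
7 | 5-methoxy-2-(3-methylbut-2-en-1-yl)-4-(4,4,5,5-tetramethyl-1,3,2-dioxaborolan-2-yl)phenol | COc1cc(O)c(CC=C(C)C)cc1B1OC(C)(C)C(C)(C)O1 | intermediate (not isolated)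
8 | 3-({2-[4-hydroxy-2-methoxy-5-(3-methylbut-2-en-1-yl)phenyl]prop-2-en-1-yl}oxy)-5-methoxyphenol | COc1cc(O)cc(OCC(=C)c2cc(CC=C(C)C)c(O)cc2OC)c1 | intermediate
9 | rac-3-({3-hydroxy-2-[4-hydroxy-2-methoxy-5-(3-methylbut-2-en-1-yl)phenyl]propyl}oxy)-5-methoxyphenol (racemic, one undefined centre) | COc1cc(O)cc(OCC(CO)c2cc(CC=C(C)C)c(O)cc2OC)c1 | intermediate
10 | rac-3-(3-hydroxy-5-methoxyphenoxy)-2-[4-hydroxy-2-methoxy-5-(3-methylbut-2-en-1-yl)phenyl]propanal (racemic) | COc1cc(O)cc(OCC(C=O)c2cc(CC=C(C)C)c(O)cc2OC)c1 | intermediate (not isolated)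
11 | rac-3,4-trans isoflavan-4,5-diol 4,5-O-phenylboronate: chroman fused to a 2-phenyl-1,3,2-dioxaborinine through O4–B(Ph)–O5 (racemic; the expected major trans isomer drawn as one enantiomer) | COc1cc3c2c(c1)OC[C@@H](c4cc(CC=C(C)C)c(O)cc4OC)[C@@H]2OB(c5ccccc5)O3 | intermediate
12 | rac-5-hydroxy-3-[4-hydroxy-2-methoxy-5-(3-methylbut-2-en-1-yl)phenyl]-7-methoxychroman-4-one (racemic, C3 labile) | COc1cc(O)c2C(=O)C(COc2c1)c1cc(CC=C(C)C)c(O)cc1OC | intermediate
13 | (3R,4R)-3-[4-hydroxy-2-methoxy-5-(3-methylbut-2-en-1-yl)phenyl]-7-methoxy-3,4-dihydro-2H-chromene-4,5-diol (3,4-cis) | COc1cc(O)c2c(c1)OC[C@@H](c1cc(CC=C(C)C)c(O)cc1OC)[C@H]2O | target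

**Step count and risks**
Total step count: 7. Longest linear sequence: 6 (steps 1, 3, 4, 5, 6, 7).

Most likely to fail, step 5. The aldehyde 10 can lose the aryloxide by β-elimination, can cyclise without the boron template at the other ortho carbon, and the boronate can fragment to a quinone methide on heating. The fallback sets out from 3 and comes back at 12. Compound 3 is borylated as in the first half of step 3 and boronate 7 is isolated. Ring C is then built on the ring A fragment instead: commercial 1-(2,6-dihydroxy-4-methoxyphenyl)ethan-1-one F2 is condensed with DMF dimethyl acetal to the enaminone (E)-3-(dimethylamino)-1-(2,6-dihydroxy-4-methoxyphenyl)prop-2-en-1-one F3, which iodine in methanol cyclises to 5-hydroxy-3-iodo-7-methoxy-4H-chromen-4-one F4. Suzuki–Miyaura coupling of F4 with 7 (PdCl2(dppf), aq K2CO3, dioxane) gives the isoflavone 5-hydroxy-3-[4-hydroxy-2-methoxy-5-(3-methylbut-2-en-1-yl)phenyl]-7-methoxy-4H-chromen-4-one F5. Under the conditions of step 7, F5 is first reduced at the C2–C3 double bond to 12 in the flask and then continues to 13.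

Step 1. C- versus O-alkylation and attack at the wrong ortho carbon limit the yield. The fallback sets out from 1 and comes back at 3. Compound 1 is alkylated on oxygen with 2 (K2CO3, acetone, 50 °C) to the prenyl ether 1-bromo-2-methoxy-4-[(3-methylbut-2-en-1-yl)oxy]benzene F1, and the prenyl group is then moved to the free ortho carbon by an acid-clay-promoted 1,3-shift (montmorillonite K10, CH2Cl2, 0 °C → rt) to give 3.

Step 7. The hydrogen-bonded 5-OH lowers the reactivity of the ketone, and the product alcohol is acid-labile. The fallback sets out from 12 and comes back at 13. Both phenols are silylated (TBSOTf, 2,6-lutidine, CH2Cl2) to rac-5-[(tert-butyldimethylsilyl)oxy]-3-{4-[(tert-butyldimethylsilyl)oxy]-2-methoxy-5-(3-methylbut-2-en-1-yl)phenyl}-7-methoxychroman-4-one F6. The same transfer hydrogenation with dynamic kinetic resolution on this unchelated ketone gives the (3R,4R)-cis bis-silyl ether of the chroman-4-ol F7, and Bu4NF in THF at 0 °C releases 13 without acid.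

Further compounds
F1 | step 1 | 1-bromo-2-methoxy-4-[(3-methylbut-2-en-1-yl)oxy]benzene | COc1cc(OCC=C(C)C)ccc1Br
F2 | step 5 | 1-(2,6-dihydroxy-4-methoxyphenyl)ethan-1-one (purchased) | COc1cc(O)c(C(C)=O)c(O)c1
F3 | step 5 | (E)-3-(dimethylamino)-1-(2,6-dihydroxy-4-methoxyphenyl)prop-2-en-1-one | COc1cc(O)c(C(=O)/C=C/N(C)C)c(O)c1
F4 | step 5 | 5-hydroxy-3-iodo-7-methoxy-4H-chromen-4-one | COc1cc(O)c2c(c1)occ(I)c2=O
F5 | step 5 | 5-hydroxy-3-[4-hydroxy-2-methoxy-5-(3-methylbut-2-en-1-yl)phenyl]-7-methoxy-4H-chromen-4-one | COc1cc(O)c2c(c1)occ(-c1cc(CC=C(C)C)c(O)cc1OC)c2=O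
F6 | step 7 | rac-5-[(tert-butyldimethylsilyl)oxy]-3-{4-[(tert-butyldimethylsilyl)oxy]-2-methoxy-5-(3-methylbut-2-en-1-yl)phenyl}-7-methoxychroman-4-one | COc1cc(O[Si](C)(C)C(C)(C)C)c2C(=O)C(COc2c1)c1cc(CC=C(C)C)c(O[Si](C)(C)C(C)(C)C)cc1OC
F7 | step 7 | (3R,4R)-5-[(tert-butyldimethylsilyl)oxy]-3-{4-[(tert-butyldimethylsilyl)oxy]-2-methoxy-5-(3-methylbut-2-en-1-yl)phenyl}-7-methoxychroman-4-ol | COc1cc(O[Si](C)(C)C(C)(C)C)c2c(c1)OC[C@@H](c1cc(CC=C(C)C)c(O[Si](C)(C)C(C)(C)C)cc1OC)[C@H]2O
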